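## Analysis of the target

Compound 25 is a linear pentamer of benzene rings, lettered A to E from the 2,4,6-trihydroxyphenyl end, joined by four diaryl ether oxygens and carrying thirteen free phenols; it has no stereocentre and no element of chirality. Ring A is a phloroglucinol whose ether carbon C4 lies between the hydroxylated C3 and C5, with the third hydroxyl on C1. Ring B carries the oxygen to ring A on B1, the oxygen to ring C on the neighbouring B2 and hydroxyls on B3 and B5; ring C is bound to ring B through C1 and to ring D through C4, with hydroxyls on C3 and C5; ring D carries the oxygen to ring C on D1, the oxygen to ring E on D2 and hydroxyls on D3 to D5; ring E is a 3,4,5-trihydroxyphenyl group. The free compound is sensitive: the pyrogallol-type rings D and E and the phloroglucinol ring A are oxidised by air, fastest in base, so all oxygens must travel protected and be released in one last, non-oxidising step. The difficulty lies in the ethers: every ether carbon except ring C C1 and ring E C1 has an oxygen substituent beside it and all rings are electron-rich, so each diaryl ether coupling pairs a hindered nucleophile with a deactivated electrophile. The A-B ether is the worst, with two oxygens flanking the ring A carbon and one flanking the ring B carbon. The plan rests on ring A: C3-C4-C5 has the pattern of a malonate (a central carbon between two carbonyl carbons) and C2-C1-C6 that of a 3-oxopentanedioate, so ring A can be built around a preformed alkyl aryl ether instead of being coupled.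

## Retrosynthetic reasoning

25 from 24. The thirteen O-H bonds are traced back to thirteen O-CH3 bonds. One kind of protecting group on all five rings means one final operation, and methyl ethers survive everything the route needs (alkoxide at reflux, hot aqueous alkali, peracid, copper catalysis near 100 °C, hydrogenolysis). The forward reaction must break only alkyl-oxygen bonds, leave the four aryl-oxygen-aryl bonds alone and be non-oxidising.

24 from 14 and 23. The bond cut is between ring C C1 and the oxygen on B2. This is the only inter-ring bond whose electrophilic carbon has no ortho substituent (in 23 the bromine sits between two C-H bonds), so the coupling has one hindered partner instead of two. It also splits the skeleton into a two-ring phenol and a three-ring bromide, the most convergent cut available. Cutting the A-B ether instead would mean joining a carbon flanked by two methoxy groups to a hindered oxygen, which is the coupling this plan is built to avoid.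

14 back to 10. These are functional-group changes only. The B2 hydroxyl of 14 comes from the benzyl ether 13 by hydrogenolysis; benzyl is orthogonal to methyl, stable to base, and is removed before any aryl bromide is present. The ring A methyl ethers of 13 come from triol 12. The two ring A C-H bonds at C2 and C6 of 12 come from the two ester groups of 10 by hydrolysis to diacid 11 and decarboxylation. The esters are not wanted in the target, but they are what makes the ring synthesis possible, and a 2,4,6-trihydroxybenzoic acid loses its carboxyl group easily.

10 from 7 and 8 (key disconnection). The C2-C3 and C5-C6 bonds of ring A are cut. This removes ring A and leaves the A-B ether oxygen attached to an sp3 malonate carbon in 7, while 8 supplies C2, C1 and C6 with the C1 oxygen. The forward reaction has to form two C-C bonds by ester acylation, close a six-membered ring and aromatise, in preference to self-condensation of 8.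

7 from 5 and 6. The bond cut is O-C(sp3). The oxygen between rings A and B is thus introduced by alkylation of a phenoxide at a malonate carbon, where steric demand is low, and not by a diaryl ether coupling.

5 back to 1. The B1 oxygen of 5 is traced to a formyl carbon in 3 (aryl migration to oxygen, through formate 4); the benzyl ether of 3 to the phenol 2; and the formyl group of 2 to ortho-formylation of 1, which has one free ortho position. The alkaline peroxide variant of the aldehyde-to-phenol oxidation needs a free ortho or para hydroxyl, which 3 no longer has, so the peracid variant is specified.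

23 from 21 and 22. The bond cut is between ring E C1 and the oxygen on D2. A boron partner is chosen because oxidative copper coupling at room temperature leaves the ring C bromide of 21 untouched; ring E is unhindered, so only the phenol is difficult.

21 back to 17 and 18. The D2 hydroxyl of 21 again comes from a formyl group (19, through formate 20). In 19 the bond between D1 and the oxygen of 18 is cut. The formyl group of 17 does two jobs: it activates the neighbouring C-Br bond for copper-mediated substitution, distinguishing it from the C-Br bond of 18 (which sits para to a phenoxide oxygen on a very electron-rich ring), and it later becomes the D2 oxygen.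

17 from 15. The formyl C-C bond is cut. 15 has only one kind of ring C-H, so the formylation (through 16) has no regiochemical choice.

## Alternatives that were turned down

Alternative 1: Ring C is made instead of ring A, from a pyranone. The disconnection is one C-C bond of ring C, between the C-H carbon C2 and the hydroxylated C3. It leads back through the open-chain diketo ester A3 to the 3-aryloxy-4-hydroxy-6-methylpyran-2-one A2, whose aryloxy group is the complete D-E unit. Forward, NaOMe would open the lactone of A2 to A3, and the methyl terminus of A3 would attack the ester carbon to close ring C as the 2-aryloxyphloroglucinol A1.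
- For: the ring closure is intramolecular, so no second component can self-condense, and building a ring in the middle of the chain is more convergent than building an end ring. On both points it is stronger than the chosen plan.
- Against: the attacking carbon is the terminal methyl group, the least acidic position of A3. The two methylenes between carbonyls are deprotonated first, so recyclisation to A2 or aldol-type closure to a resorcinol is the easier path. In the chosen plan both new C-C bonds come from doubly stabilised methylene enolates.
- Against: A2 needs an oxygen nucleophile attached to C3 of a hydroxypyranone, a carbon that is itself nucleophilic, which calls for an umpolung step with a hindered D-E phenol.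
- Against, most seriously: A1 has three free hydroxyls on ring C, of which exactly one (para to the ether) must be joined to the hindered B2 carbon while the two ortho hydroxyls stay free.
- In exchange the chosen plan offers a ring whose three hydroxyls are all free in the target, so no differentiation is needed, and the hindered A-B ether is never formed by coupling.

Alternative 2: Ring D, the pentaoxygenated ring, is made by ring expansion of a cyclobutenone (Moore rearrangement). The disconnection is the D5-D6 bond and leads back to the 4-(1-aryloxyvinyl)-4-hydroxy-2,3-dimethoxycyclobutenone A5, the aryl group being a protected ring C. Forward, heating A5 in toluene would open the four-membered ring in a four-electron process to the dienylketene A6, which closes by six-electron electrocyclisation and tautomerises to the hydroquinone A4.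
- For: it attacks the most heavily oxygenated ring directly, places all five oxygens of ring D without regiochemical ambiguity, runs under neutral thermal conditions and is an established reaction type. On certainty of the ring-forming step and on the difficulty of the ring addressed it is stronger than the chosen plan, whose ring D comes from a trimethoxyarene by formylation and oxidation.
- Against: A5 requires an alpha-metallated aryl vinyl ether of a 2,6-dimethoxyphenol, added to a squarate ester at low temperature; metallation of the aryl ring next to a methoxy group competes.
- Against: A4 is an air-sensitive hydroquinone with two free hydroxyls (D2 and D5) that must be told apart before ring E goes onto the more hindered one.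
- Against: the A-B ether would still have to be made by coupling.
- In exchange the chosen plan offers a ring synthesis from two bulk esters under alkoxide, no hydroxyl differentiation and removal of the worst coupling, with fewer operations in the arm that carries the new ring.

Alternative 3: No ring is built; two hydroxyls are installed last. The disconnection is two C-O bonds, at ring A C1 and at ring B B5, leading back to the dideoxy undecamethyl pentamer A8. Forward, A8 would be borylated with B2pin2 under [Ir(OMe)(cod)]2 and 4,4'-di-tert-butyl-2,2'-bipyridine, and the two C-B bonds oxidised with Oxone in the same flask to give the diol A7.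
- For: the selectivity argument is sound, since these two C-H bonds are the only ones in A8 without an ortho substituent and this borylation is governed by sterics. Rings A and B would start from simpler phenols, and the reaction type is established, which the chosen ring closure is not. On predictability of the key step, and probably on step count, it is the stronger plan.
- Against: it forms no skeletal bond, so all four diaryl ethers, including the A-B ether between a 2,6-dimethoxyphenyl carbon and a catechol-type oxygen, must come from hindered couplings. That is the real difficulty of the target.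
- Against: the borylation must go to completion twice on a very electron-rich, slowly reacting substrate at the end of the synthesis; partial conversion would leave mono- and bis-functionalised pentamers of very similar polarity.
- In exchange the chosen plan places its risk at an early step on inexpensive material and replaces the hardest ether coupling by a phenoxide alkylation followed by ring construction.

Key step: step 5

Assumption: the target is achiral; 1, 6, 8, 15, 18 and 22 are taken as purchasable; both aldehyde-to-phenol oxidations are run with peracid because the alkaline hydrogen peroxide Dakin variant needs a free ortho or para hydroxyl.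

## Route

Step 1  
Reactants: 1 2,4-dimethoxyphenol  
Product: 2 2-hydroxy-3,5-dimethoxybenzaldehyde  
Conditions: MgCl2, Et3N, (CH2O)n, MeCN, reflux; then 1 M HCl  
Reagents that add atoms: formaldehyde (as paraformaldehyde), C=O  
Why: Magnesium-mediated ortho-formylation (Casnati-Skattebøl): the magnesium phenoxide delivers formaldehyde to the only free ortho position, and a second formaldehyde oxidises the benzylic alkoxide by hydride transfer.

Step 2  
Reactants: 2 2-hydroxy-3,5-dimethoxybenzaldehyde  
Product: 3 2-(benzyloxy)-3,5-dimethoxybenzaldehyde  
Conditions: BnBr, K2CO3, DMF, 60 °C  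
Reagents that add atoms: benzyl bromide, BrCc1ccccc1  
Why: Williamson etherification of a phenol made more acidic by the ortho formyl group; the benzyl group is later removed by hydrogenolysis without touching methyl ethers.

Step 3  
Reactants: 3 2-(benzyloxy)-3,5-dimethoxybenzaldehyde  
Product: 5 2-(benzyloxy)-3,5-dimethoxyphenol, via aryl formate 4 (not isolated)  
Conditions: mCPBA, CH2Cl2, 0 °C to rt; then K2CO3, MeOH, rt  
Reagents that add atoms: 3-chloroperoxybenzoic acid (mCPBA), OOC(=O)c1cccc(Cl)c1  
Why: Baeyer-Villiger (Dakin-type) oxidation: the electron-rich aryl group with an ortho alkoxy substituent migrates in preference to hydride to give formate 4, which mild methanolysis cleaves to the phenol.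

Step 4  
Reactants: 5 2-(benzyloxy)-3,5-dimethoxyphenol, 6 diethyl bromomalonate  
Product: 7 diethyl 2-[2-(benzyloxy)-3,5-dimethoxyphenoxy]malonate  
Conditions: K2CO3, acetone, reflux  
Reagents that add atoms: none  
Why: SN2 O-alkylation of the phenoxide at the doubly activated secondary bromide (Williamson ether synthesis); carbonate is too weak to start Claisen chemistry, and the aryloxy group shields the product from further alkylation.

Step 5  
Reactants: 7 diethyl 2-[2-(benzyloxy)-3,5-dimethoxyphenoxy]malonate, 8 diethyl 3-oxopentanedioate  
Product: 10 diethyl 5-[2-(benzyloxy)-3,5-dimethoxyphenoxy]-2,4,6-trihydroxybenzene-1,3-dicarboxylate, via open-chain triester 9 (not isolated)  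
Conditions: 8, NaOEt (1.0 equiv), EtOH, 0 °C, added over 6 h to 7 (1.5 equiv) in EtOH at reflux; NaOEt (1.2 equiv), EtOH distilled off, toluene, 110 °C; then 1 M HCl, 0 °C  
Reagents that add atoms: none  
Why: Proposed new method: the sodium enolate of 8 attacks one ester carbonyl of 7 and expels ethoxide (crossed Claisen acylation, forming C2-C3) to give 9, whose remaining methylene then attacks the second malonate-derived ester in a 6-exo-trig Dieckmann closure (forming C5-C6), and the cyclohexane-1,3,5-trione so formed tautomerises to the benzene ring. The closest known reaction is the alkoxide-mediated condensation of unsubstituted malonic esters with 3-oxopentanedioate esters to phloroglucinol dicarboxylates; a malonate carrying an aryloxy group on its central carbon has not been used in it. Both acylations are reversible, and aromatisation together with salt formation of the acidic product is the sink that pulls them forward; O-acylation to pyranones is reversible under ethoxide and drains into the same sink. The aryloxy carbon keeps its hydrogen, so the ring can enolise fully, and an oxygen on a carbon alpha to the carbonyls cannot be lost by beta-elimination. No stereocentre is formed. The selectivity needed is crossed condensation over self-condensation of 8: 8 is the more acidic partner, is fully enolised before addition and is fed slowly into hot excess 7, so its enolate meets 7 and not neutral 8. Because 8 holds the base, 7 stays largely protonated and therefore electrophilic during the first acylation; the second portion of base is added only for the ring closure.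

Step 6  
Reactants: 10 diethyl 5-[2-(benzyloxy)-3,5-dimethoxyphenoxy]-2,4,6-trihydroxybenzene-1,3-dicarboxylate  
Product: 12 2-[2-(benzyloxy)-3,5-dimethoxyphenoxy]benzene-1,3,5-triol, via dicarboxylic acid 11 (not isolated)  
Conditions: 2 M NaOH (degassed), reflux, Ar; then conc. HCl to pH 1, 80 °C  
Reagents that add atoms: none  
Why: Saponification followed by decarboxylation of a 2,4,6-trihydroxybenzene-1,3-dicarboxylic acid, which loses CO2 readily because ring protonation next to the carboxyl gives a beta-keto acid tautomer; exclusion of air protects the phloroglucinol anion.

Step 7  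
Reactants: 12 2-[2-(benzyloxy)-3,5-dimethoxyphenoxy]benzene-1,3,5-triol  
Product: 13 2-[2-(benzyloxy)-3,5-dimethoxyphenoxy]-1,3,5-trimethoxybenzene  
Conditions: Me2SO4, K2CO3, acetone, reflux, Ar  
Reagents that add atoms: dimethyl sulfate, COS(=O)(=O)OC  
Why: Exhaustive O-methylation with a hard methylating agent and K2CO3 in acetone, the standard conditions that favour O- over C-alkylation of phloroglucinols.

Step 8  
Reactants: 13 2-[2-(benzyloxy)-3,5-dimethoxyphenoxy]-1,3,5-trimethoxybenzene  
Product: 14 2,4-dimethoxy-6-(2,4,6-trimethoxyphenoxy)phenol  
Conditions: H2 (1 atm), 10% Pd/C, EtOAc/MeOH, rt  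
Reagents that add atoms: none  
Why: Catalytic hydrogenolysis of the benzyl ether; methyl and diaryl ethers are inert and no halogen is present at this stage.

Step 9  
Reactants: 15 5-bromo-1,2,3-trimethoxybenzene  
Product: 17 6-bromo-2,3,4-trimethoxybenzaldehyde, via chloro(methoxy)methyl arene 16 (not isolated)  
Conditions: Cl2CHOMe, TiCl4, CH2Cl2, -10 to 0 °C; then ice, 1 M HCl  
Reagents that add atoms: dichloromethyl methyl ether, COC(Cl)Cl; water, O  
Why: Rieche formylation: the only kind of ring C-H in 15 is ortho and para to methoxy groups, so a single regioisomer is expected, and the low temperature limits Lewis-acid demethylation; 16 is hydrolysed on work-up.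

Step 10  
Reactants: 17 6-bromo-2,3,4-trimethoxybenzaldehyde, 18 4-bromo-2,6-dimethoxyphenol  
Product: 19 6-(4-bromo-2,6-dimethoxyphenoxy)-2,3,4-trimethoxybenzaldehyde  
Conditions: CuI (10 mol %), picolinic acid (20 mol %), K3PO4, DMSO, 90 °C, Ar  
Reagents that add atoms: none  
Why: Copper-catalysed Ullmann ether synthesis: the C-Br bond of 17 is activated by the ortho formyl group, whereas the C-Br bond of 18 lies para to the phenoxide oxygen on an electron-rich ring and should stay intact; picolinic acid is a ligand suited to 2,6-disubstituted phenols.

Step 11  
Reactants: 19 6-(4-bromo-2,6-dimethoxyphenoxy)-2,3,4-trimethoxybenzaldehyde  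
Product: 21 6-(4-bromo-2,6-dimethoxyphenoxy)-2,3,4-trimethoxyphenol, via aryl formate 20 (not isolated)  
Conditions: mCPBA, CH2Cl2, 0 °C to rt; then K2CO3, MeOH, rt  
Reagents that add atoms: 3-chloroperoxybenzoic acid (mCPBA), OOC(=O)c1cccc(Cl)c1  
Why: Baeyer-Villiger oxidation of a benzaldehyde flanked by methoxy and aryloxy groups and para to a methoxy group, an arrangement that strongly favours aryl migration; methanolysis of 20 frees the D2 hydroxyl.

Step 12  
Reactants: 21 6-(4-bromo-2,6-dimethoxyphenoxy)-2,3,4-trimethoxyphenol, 22 (3,4,5-trimethoxyphenyl)boronic acid  
Product: 23 5-bromo-1,3-dimethoxy-2-[3,4,5-trimethoxy-2-(3,4,5-trimethoxyphenoxy)phenoxy]benzene  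
Conditions: Cu(OAc)2 (1 equiv, re-oxidised by air), pyridine, 4 Å MS, CH2Cl2, dry air, rt  
Reagents that add atoms: none  
Why: Chan-Lam oxidative C-O coupling mediated by divalent copper at room temperature; aryl bromides are inert under these conditions, the boronic acid is electron-rich and has no ortho substituent, and only the phenol is hindered.

Step 13  
Reactants: 14 2,4-dimethoxy-6-(2,4,6-trimethoxyphenoxy)phenol, 23 5-bromo-1,3-dimethoxy-2-[3,4,5-trimethoxy-2-(3,4,5-trimethoxyphenoxy)phenoxy]benzene  
Product: 24 2-(2-{3,5-dimethoxy-4-[3,4,5-trimethoxy-2-(3,4,5-trimethoxyphenoxy)phenoxy]phenoxy}-3,5-dimethoxyphenoxy)-1,3,5-trimethoxybenzene (trideca-O-methyl ether of the target)  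
Conditions: CuI (20 mol %), picolinic acid (40 mol %), K3PO4, DMSO, 100 °C, Ar  
Reagents that add atoms: none  
Why: Ullmann ether synthesis of a hindered phenol with an aryl bromide whose C-Br carbon lies between two C-H bonds; the picolinic acid/K3PO4/DMSO system is established for di-ortho-substituted phenols and electron-rich bromides, and the 2-aryloxyphenoxide of 14 cannot undergo Smiles rearrangement because the ring that would migrate is electron-rich.

Step 14  
Reactants: 24 trideca-O-methyl ether of the target  
Product: 25 2-(2-{3,5-dihydroxy-4-[3,4,5-trihydroxy-2-(3,4,5-trihydroxyphenoxy)phenoxy]phenoxy}-3,5-dihydroxyphenoxy)benzene-1,3,5-triol (CNP0243665.0)  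
Conditions: BBr3 (excess), CH2Cl2, -78 °C to rt; then H2O, 0 °C; Ar throughout  
Reagents that add atoms: none  
Why: Lewis-acid ether cleavage: BBr3 coordinates each methoxy oxygen and bromide attacks the methyl group, so only alkyl-oxygen bonds break and the four diaryl ethers persist; hydrolysis of the aryl borates under argon should release the thirteen phenols.

## Compound list

1 | 2,4-dimethoxyphenol | COc1ccc(O)c(OC)c1 | starting material  
2 | 2-hydroxy-3,5-dimethoxybenzaldehyde | O=Cc1cc(OC)cc(OC)c1O | intermediate  
3 | 2-(benzyloxy)-3,5-dimethoxybenzaldehyde | O=Cc1cc(OC)cc(OC)c1OCc1ccccc1 | intermediate  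
4 | 2-(benzyloxy)-3,5-dimethoxyphenyl formate | O=COc1cc(OC)cc(OC)c1OCc1ccccc1 | intermediate  
5 | 2-(benzyloxy)-3,5-dimethoxyphenol | Oc1cc(OC)cc(OC)c1OCc1ccccc1 | intermediate  
6 | diethyl bromomalonate | CCOC(=O)C(Br)C(=O)OCC | starting material  
7 | diethyl 2-[2-(benzyloxy)-3,5-dimethoxyphenoxy]malonate | CCOC(=O)C(Oc1cc(OC)cc(OC)c1OCc1ccccc1)C(=O)OCC | intermediate  
8 | diethyl 3-oxopentanedioate | CCOC(=O)CC(=O)CC(=O)OCC | starting material  
9 | diethyl 2-[2-(benzyloxy)-3,5-dimethoxyphenoxy]-4-(ethoxycarbonyl)-3,5-dioxoheptanedioate (mixture of stereoisomers and enol forms) | CCOC(=O)CC(=O)C(C(=O)OCC)C(=O)C(Oc1cc(OC)cc(OC)c1OCc1ccccc1)C(=O)OCC | intermediate  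
10 | diethyl 5-[2-(benzyloxy)-3,5-dimethoxyphenoxy]-2,4,6-trihydroxybenzene-1,3-dicarboxylate | CCOC(=O)c1c(O)c(Oc2cc(OC)cc(OC)c2OCc2ccccc2)c(O)c(C(=O)OCC)c1O | intermediate  
11 | 5-[2-(benzyloxy)-3,5-dimethoxyphenoxy]-2,4,6-trihydroxybenzene-1,3-dicarboxylic acid | OC(=O)c1c(O)c(Oc2cc(OC)cc(OC)c2OCc2ccccc2)c(O)c(C(=O)O)c1O | intermediate  
12 | 2-[2-(benzyloxy)-3,5-dimethoxyphenoxy]benzene-1,3,5-triol | Oc1cc(O)c(Oc2cc(OC)cc(OC)c2OCc2ccccc2)c(O)c1 | intermediate  
13 | 2-[2-(benzyloxy)-3,5-dimethoxyphenoxy]-1,3,5-trimethoxybenzene | COc1cc(OC)c(Oc2cc(OC)cc(OC)c2OCc2ccccc2)c(OC)c1 | intermediate  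
14 | 2,4-dimethoxy-6-(2,4,6-trimethoxyphenoxy)phenol | COc1cc(OC)c(Oc2cc(OC)cc(OC)c2O)c(OC)c1 | intermediate  
15 | 5-bromo-1,2,3-trimethoxybenzene | COc1cc(Br)cc(OC)c1OC | starting material  
16 | 1-bromo-2-[chloro(methoxy)methyl]-3,4,5-trimethoxybenzene (racemic) | COC(Cl)c1c(Br)cc(OC)c(OC)c1OC | intermediate  
17 | 6-bromo-2,3,4-trimethoxybenzaldehyde | O=Cc1c(Br)cc(OC)c(OC)c1OC | intermediate  
18 | 4-bromo-2,6-dimethoxyphenol | COc1cc(Br)cc(OC)c1O | starting material  
19 | 6-(4-bromo-2,6-dimethoxyphenoxy)-2,3,4-trimethoxybenzaldehyde | O=Cc1c(Oc2c(OC)cc(Br)cc2OC)cc(OC)c(OC)c1OC | intermediate  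
20 | 6-(4-bromo-2,6-dimethoxyphenoxy)-2,3,4-trimethoxyphenyl formate | O=COc1c(Oc2c(OC)cc(Br)cc2OC)cc(OC)c(OC)c1OC | intermediate  
21 | 6-(4-bromo-2,6-dimethoxyphenoxy)-2,3,4-trimethoxyphenol | Oc1c(Oc2c(OC)cc(Br)cc2OC)cc(OC)c(OC)c1OC | intermediate  
22 | (3,4,5-trimethoxyphenyl)boronic acid | COc1cc(B(O)O)cc(OC)c1OC | starting material  
23 | 5-bromo-1,3-dimethoxy-2-[3,4,5-trimethoxy-2-(3,4,5-trimethoxyphenoxy)phenoxy]benzene | COc1cc(Br)cc(OC)c1Oc1cc(OC)c(OC)c(OC)c1Oc1cc(OC)c(OC)c(OC)c1 | intermediate  
24 | 2-(2-{3,5-dimethoxy-4-[3,4,5-trimethoxy-2-(3,4,5-trimethoxyphenoxy)phenoxy]phenoxy}-3,5-dimethoxyphenoxy)-1,3,5-trimethoxybenzene | COc1cc(OC)c(Oc2cc(OC)cc(OC)c2Oc2cc(OC)c(Oc3cc(OC)c(OC)c(OC)c3Oc3cc(OC)c(OC)c(OC)c3)c(OC)c2)c(OC)c1 | intermediate  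
25 | 2-(2-{3,5-dihydroxy-4-[3,4,5-trihydroxy-2-(3,4,5-trihydroxyphenoxy)phenoxy]phenoxy}-3,5-dihydroxyphenoxy)benzene-1,3,5-triol | Oc1cc(O)c(Oc2cc(O)cc(O)c2Oc2cc(O)c(Oc3cc(O)c(O)c(O)c3Oc3cc(O)c(O)c(O)c3)c(O)c2)c(O)c1 | target  

## Step count and least certain steps

Total: 14 steps. Longest linear sequence: 10 steps (steps 1 to 8, then 13 and 14); the C-D-E arm is steps 9 to 12.

Step 5 (key step, proposed new method). Self-condensation of the keto diester and retro-Claisen loss of an ethoxycarbonyl group from 7 may outrun the crossed acylation, because the malonate carbonyls of 7 are shielded by the ortho-substituted aryloxy group and are switched off whenever 7 is deprotonated; the sequence may also stall before ring closure. Fallback, by known chemistry: abandon the ring construction and form the A-B ether by copper-catalysed Ullmann coupling of phenol 5 with purchased 2-iodo-1,3,5-trimethoxybenzene (COc1cc(OC)c(I)c(OC)c1; CuI, picolinic acid, K3PO4, DMSO, 110 °C). This sets out from 5 and returns to the route at 13, bypassing 7 to 12, and makes no new compound (F0). It is the hindered coupling the main route avoids, so only modest efficiency is to be expected.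

Step 10. The hindered, easily oxidised phenoxide of 18 may couple slowly, after which copper can begin to activate the C-Br bond of 18 or of 19, leading to oligomeric ethers and hydrodebromination. Fallback: replace the copper step by a metal-free SNAr. Rieche formylation of purchased 5-fluoro-1,2,3-trimethoxybenzene (COc1cc(F)cc(OC)c1OC) under the conditions of step 9 should give 6-fluoro-2,3,4-trimethoxybenzaldehyde F1, whose fluorine, ortho to the formyl group, is displaced by the phenoxide of 18 (Cs2CO3, DMSO, 110 °C). The fallback sets out from 18 and returns at 19; no C-Br bond can react under these conditions.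

Step 12. Slow C-O bond formation at the di-ortho-substituted phenoxide of 21 would let protodeboronation and oxidative homocoupling of 22 consume the boron partner. Fallback: Ullmann coupling of 21 with purchased 5-iodo-1,2,3-trimethoxybenzene (COc1cc(I)cc(OC)c1OC, 3 equiv; CuI, picolinic acid, K3PO4, DMSO, 80 °C), relying on the faster reaction of an aryl iodide than of the ring C bromide and on the excess of iodide. It sets out from 21 and returns at 23, making no new compound (F0).

Step 13. The phenoxide of 14 is flanked by a methoxy group and a bulky aryloxy group; if its binding to copper is too slow, hydrodebromination of 23 and oxidative decay of the phenoxide take over. Fallback: move from halide to boron on ring C. Bromine-lithium exchange on 23 (n-BuLi, THF, -78 °C), then B(OiPr)3 and acidic work-up, should give {3,5-dimethoxy-4-[3,4,5-trimethoxy-2-(3,4,5-trimethoxyphenoxy)phenoxy]phenyl}boronic acid F2, which is coupled with 14 under Chan-Lam conditions (Cu(OAc)2, pyridine, 4 Å MS, CH2Cl2, air, rt). The fallback sets out from 23 and returns at 24.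

Step 14. Thirteen ether cleavages must all go to completion; precipitation of partly cleaved aryl borates can stop the reaction early, and the pyrogallol rings D and E can be oxidised during aqueous isolation. Fallback: after BBr3 treatment of 24 and removal of boron by evaporation with methanol, the crude polyphenol is acetylated at once (Ac2O, pyridine) to the trideca-O-acetate of the target F3. F3 is stable to air and separable by chromatography from congeners still holding a methyl ether; acid methanolysis under argon (HCl in MeOH, rt) then releases 25. The fallback sets out from 24 and returns at 25.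

## Further compounds

F0 | step 5 | none | none  
F1 | step 10 | 6-fluoro-2,3,4-trimethoxybenzaldehyde | O=Cc1c(F)cc(OC)c(OC)c1OC  
F0 | step 12 | none | none  
F2 | step 13 | {3,5-dimethoxy-4-[3,4,5-trimethoxy-2-(3,4,5-trimethoxyphenoxy)phenoxy]phenyl}boronic acid | COc1cc(B(O)O)cc(OC)c1Oc1cc(OC)c(OC)c(OC)c1Oc1cc(OC)c(OC)c(OC)c1  
F3 | step 14 | trideca-O-acetate of the target | CC(=O)Oc1cc(OC(C)=O)c(Oc2cc(OC(C)=O)cc(OC(C)=O)c2Oc2cc(OC(C)=O)c(Oc3cc(OC(C)=O)c(OC(C)=O)c(OC(C)=O)c3Oc3cc(OC(C)=O)c(OC(C)=O)c(OC(C)=O)c3)c(OC(C)=O)c2)c(OC(C)=O)c1  
A1 | alternative 1 | 2-[3,4,5-trimethoxy-2-(3,4,5-trimethoxyphenoxy)phenoxy]benzene-1,3,5-triol | Oc1cc(O)c(Oc2cc(OC)c(OC)c(OC)c2Oc2cc(OC)c(OC)c(OC)c2)c(O)c1  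
A2 | alternative 1 | 4-hydroxy-6-methyl-3-[3,4,5-trimethoxy-2-(3,4,5-trimethoxyphenoxy)phenoxy]-2H-pyran-2-one | Cc1cc(O)c(Oc2cc(OC)c(OC)c(OC)c2Oc2cc(OC)c(OC)c(OC)c2)c(=O)o1  
A3 | alternative 1 | methyl 3,5-dioxo-2-[3,4,5-trimethoxy-2-(3,4,5-trimethoxyphenoxy)phenoxy]hexanoate | COC(=O)C(Oc1cc(OC)c(OC)c(OC)c1Oc1cc(OC)c(OC)c(OC)c1)C(=O)CC(C)=O  
A4 | alternative 2 | 5-[4-(benzyloxy)-2,6-dimethoxyphenoxy]-2,3-dimethoxybenzene-1,4-diol | COc1c(O)cc(Oc2c(OC)cc(OCc3ccccc3)cc2OC)c(O)c1OC  
A5 | alternative 2 | 4-{1-[4-(benzyloxy)-2,6-dimethoxyphenoxy]ethenyl}-4-hydroxy-2,3-dimethoxycyclobut-2-en-1-one | COC1=C(OC)C(O)(C(=C)Oc2c(OC)cc(OCc3ccccc3)cc2OC)C1=O  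
A6 | alternative 2 | (3Z)-5-[4-(benzyloxy)-2,6-dimethoxyphenoxy]-4-hydroxy-2,3-dimethoxyhexa-1,3,5-trien-1-one | O=C=C(OC)/C(OC)=C(O)\C(=C)Oc1c(OC)cc(OCc2ccccc2)cc1OC  
A7 | alternative 3 | undeca-O-methyl ether of the target with free hydroxyls on ring A C1 and ring B B5 | COc1cc(O)cc(OC)c1Oc1cc(O)cc(OC)c1Oc1cc(OC)c(Oc2cc(OC)c(OC)c(OC)c2Oc2cc(OC)c(OC)c(OC)c2)c(OC)c1  
A8 | alternative 3 | dideoxy undeca-O-methyl pentamer lacking the oxygens on ring A C1 and ring B B5 | COc1cccc(OC)c1Oc1cccc(OC)c1Oc1cc(OC)c(Oc2cc(OC)c(OC)c(OC)c2Oc2cc(OC)c(OC)c(OC)c2)c(OC)c1  
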